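Every unit of starting material charged stays in the flask in some form, yet in ash at 120 min target and side product A together hold 18.0%, so 82.0% of the charge stands unread.

| flask | starting material | reagent | remark | time |
|---|---|---|---|---|
| ash | 19 mM | 54.6 mM | run made earlier |  |
| cedar | 50 mM | 54.6 mM | run made earlier |  |
| alder | 160 mM | 54.6 mM | run made earlier |  |
| oak | 42 mM | 38 mM | run made earlier |  |
| teal | 42 mM | 54.6 mM |  | 4.0 h |
| green | 42 mM | 150 mM |  | 4.0 h |
| ochre | 15 mM | 15.0 mM |  | 4.0 h |
| red | 150 mM | 15.0 mM |  | 4.0 h |
| amber | 20 mM | 80.0 mM |  | 4.0 h |

| run | time / min | target / % | side product A / % |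
|---|---|---|---|
| ash | 25.0 | 0 | 4 |
| ash | 50.0 | 0 | 6 |
| ash | 80.0 | 5 | 11 |
| ash | 90.0 | 2 | 10 |
| ash | 120 | 3 | 15 |
| cedar | 10.0 | 0 | 0 |
| cedar | 30.0 | 1 | 2 |
| cedar | 60.0 | 0 | 4 |
| cedar | 80.0 | 2 | 8 |
| cedar | 120 | 7 | 15 |
| alder | 10.0 | 0 | 4 |
| alder | 30.0 | 0 | 3 |
| alder | 60.0 | 4 | 3 |
| alder | 80.0 | 1 | 8 |
| alder | 120 | 2 | 10 |
| oak | 25.0 | 1 | 3 |
| oak | 50.0 | 0 | 6 |
| oak | 80.0 | 0 | 9 |
| oak | 90.0 | 3 | 9 |
| oak | 120 | 5 | 15 |

(standard deviation of a reading: 1.5 percentage points)

- percent here means starting material units held: one side product B counts as two

* all flasks from highest to lowest share of target in all that became target or side product A or isomer of the product or side product B, at 4.0 h (teal / green / ochre / red / amber)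
* the share of target in all that became target or side product A or isomer of the product or side product B of the flask you put first, at 4.0 h
* the share of target in all that became target or side product A or isomer of the product or side product B of the flask you put last, at 4.0 h

What the readings do give is the tilt, target per unit of side product A, summed over the last readings of ash, cedar and alder: 0.300. Each reading carries 1.5 percentage points, against target readings of 2% to 7%, so the tilt is rough. Two chemists argue over it, and both read target's lag as growth near the square of time, which makes the tilt grow in proportion to time.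

She holds that the tilt ignores reagent: oak, at 38 mM, reads 0.333, above the tilt. So she expects 0.600 in every flask at 4.0 h.

He holds that the tilt also follows reagent, a pseudo-first-order capture with reagent near its charge. His oak target would be 3.13%, a gap of 1.9 points from the reading, against a scatter of 1.5 points. He expects 1.65 in green, 0.879 in amber and 0.165 in ochre and red alike.

I side with him and commit to these tilts, not to shares. Alder's side product A of 10% is lower than cedar's 15%, so I set red under ochre.

The forecast stands on his side, with shares of its own: green > amber > teal > ochre > red, top 50%, low 4%. Its ground: “High reagent and dilute starting material should therefore favour target.”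

The simulation gives green > amber > teal > ochre > red, top 31.5%, low 3.42%.

    starting material ⇌ intermediate A (K = 1.90, k = 0.580 min⁻¹)
    intermediate A → intermediate B (k = 0.0400 min⁻¹)
    intermediate B → side product A (k = 0.00250 min⁻¹)
    reagent + intermediate B → intermediate C (k = 0.0680 M⁻¹ min⁻¹)
    intermediate C → target (k = 0.0110 min⁻¹)
    target ⇌ isomer of the product (K = 0.960, k = 0.0780 min⁻¹)
    starting material + intermediate B → side product B (k = 0.410 M⁻¹ min⁻¹)

Green's tilt comes to 1.45, near his 1.65 and far from her 0.600. In red, target and isomer of the product relax into each other with a half-life of 0.0725 h, short against 4.0 h. Green at 4.00 h holds 23.7% target beside 21.7% isomer of the product, and the asked share counts both.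

Take red with 38 mM of reagent: the tilt reckons 0.418. That neighbour flask computes to 5.51% target per 21.0% side product A, a tilt of 0.262, with 42.5% of its reagent left and a share of 7.84%.

The runs come from a simulation with constants of no real substance; noise was put on by code.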